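## Retrosynthetic overview

1. Rings: A = methyl orsellinate ring, B = central ring, C = formyl ester ring. Praesorether F is cut at the bond between the CH2 on ring B and C3 of ring A, giving methyl orsellinate 17 and the ring B–ring C diaryl ether 16, which carries the bridge carbon as CH2OMe.
2. Enabling feature: the CH2 carbon on ring B lies between two phenolic OH groups (both ring B carbons ortho to it), so 16 loses methanol to an ortho-quinone methide. C3 of ring A lies between the C2 and C4 hydroxyls and is the carbon that captures it, as in the presumed biosynthesis.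
3. 16 comes from its tris-MOM ether 15, which comes from SNAr of ring B phenol 8 on ring C fluoride 14 (C–F flanked by CHO and CO2Me).
4. 8 comes from orcinol 1 (MOM, lithiation between the OMOM groups with MOMCl as C1 electrophile, bromination, Br/Li exchange–borylation–oxidation). 14 comes from 3-fluoro-5-methylphenol 9 (MOM, para-bromination, lithiation between F and OMOM then DMF, methoxycarbonylation).
5. No ring is formed in the route: rings B and C are joined first (ether), ring A last (methylene).

Key step: step 11

Remark: the target has no stereocentre, so no stereocontrol is needed; 1, 9 and 17 are taken as commercial.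

## Route

Step 1
Reactants: 1 orcinol (5-methylbenzene-1,3-diol)
Product: 2 1,3-bis(methoxymethoxy)-5-methylbenzene
Conditions: MOMCl (2.5 equiv), i-Pr2NEt (3 equiv), CH2Cl2, 0 °C to rt
Reagents that add atoms: chloromethyl methyl ether (MOMCl), COCCl
Why: Williamson-type O-alkylation of both phenols by the α-chloro ether installs two MOM ethers that later direct lithiation and come off under mild acid.

Step 2
Reactants: 2 1,3-bis(methoxymethoxy)-5-methylbenzene
Product: 4 1,3-bis(methoxymethoxy)-2-(methoxymethyl)-5-methylbenzene, via aryllithium 3 (not isolated)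
Conditions: n-BuLi (1.1 equiv), THF, 0 °C, 1 h; then MOMCl (1.3 equiv), −78 °C to rt
Reagents that add atoms: chloromethyl methyl ether (MOMCl), COCCl
Why: Directed ortho-metalation at the only C–H flanked by both OMOM groups, then SN2 alkylation of the aryllithium by the α-chloro ether, should give the benzylic methyl ether that serves as the masked bridge carbon.

Step 3
Reactants: 4 1,3-bis(methoxymethoxy)-2-(methoxymethyl)-5-methylbenzene
Product: 5 2-bromo-3,5-bis(methoxymethoxy)-4-(methoxymethyl)-1-methylbenzene
Conditions: NBS (1.0 equiv), MeCN, 0 °C, dark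
Reagents that add atoms: N-bromosuccinimide (NBS), O=C1CCC(=O)N1Br
Why: Electrophilic aromatic bromination; the two remaining ring C–H positions are equivalent by symmetry and each is ortho and para to an OMOM group, so a single monobromide is expected.

Step 4
Reactants: 5 2-bromo-3,5-bis(methoxymethoxy)-4-(methoxymethyl)-1-methylbenzene
Product: 8 2,4-bis(methoxymethoxy)-3-(methoxymethyl)-6-methylphenol, via aryllithium 6 (not isolated), via arylboronate 7 (not isolated)
Conditions: n-BuLi (1.05 equiv), THF, −78 °C; B(OMe)3 (1.5 equiv), −78 to 0 °C; then H2O2 (30% aq.), NaOH (aq.), 0 °C; Na2S2O3 quench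
Reagents that add atoms: hydrogen peroxide, OO
Why: Bromine–lithium exchange outruns any deprotonation at −78 °C, and borylation followed by peroxide oxidation of the arylboronate (1,2-aryl shift from boron to oxygen) should give the phenol.

Step 5
Reactants: 9 3-fluoro-5-methylphenol
Product: 10 1-fluoro-3-(methoxymethoxy)-5-methylbenzene
Conditions: MOMCl (1.3 equiv), i-Pr2NEt (1.5 equiv), CH2Cl2, 0 °C to rt
Reagents that add atoms: chloromethyl methyl ether (MOMCl), COCCl
Why: Williamson-type O-alkylation gives the MOM ether that directs both the bromination and the later lithiation.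

Step 6
Reactants: 10 1-fluoro-3-(methoxymethoxy)-5-methylbenzene
Product: 11 2-bromo-1-fluoro-5-(methoxymethoxy)-3-methylbenzene
Conditions: NBS (1.0 equiv), MeCN, 0 °C to rt
Reagents that add atoms: N-bromosuccinimide (NBS), O=C1CCC(=O)N1Br
Why: Electrophilic aromatic bromination of an aryl ether by NBS in MeCN is para-selective, which places bromine between F and CH3, the future ester carbon.

Step 7
Reactants: 11 2-bromo-1-fluoro-5-(methoxymethoxy)-3-methylbenzene
Product: 13 3-bromo-2-fluoro-6-(methoxymethoxy)-4-methylbenzaldehyde, via aryllithium 12 (not isolated)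
Conditions: LiN(i-Pr)2 (1.1 equiv), THF, −78 °C, 1 h; then DMF (2 equiv), −78 °C; aqueous work-up
Reagents that add atoms: N,N-dimethylformamide (DMF), CN(C)C=O
Why: Directed ortho-lithiation by the amide base at the C–H flanked by F and OMOM (the most acidic site, with no attack on C–Br) followed by formylation of the aryllithium with DMF.

Step 8
Reactants: 13 3-bromo-2-fluoro-6-(methoxymethoxy)-4-methylbenzaldehyde
Product: 14 methyl 2-fluoro-3-formyl-4-(methoxymethoxy)-6-methylbenzoate
Conditions: Pd(OAc)2 (5 mol %), Xantphos (6 mol %), CO (1 atm), NEt3 (3 equiv), MeOH (10 equiv), toluene, 80 °C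
Reagents that add atoms: carbon monoxide, [C-]#[O+]; methanol, CO
Why: Palladium-catalysed methoxycarbonylation (Heck carbonylation) of the aryl bromide, with a weak amine base in toluene so that methoxide stays too low for SNAr at the C–F bond.

Step 9
Reactants: 8 2,4-bis(methoxymethoxy)-3-(methoxymethyl)-6-methylphenol; 14 methyl 2-fluoro-3-formyl-4-(methoxymethoxy)-6-methylbenzoate
Product: 15 methyl 2-[2,4-bis(methoxymethoxy)-3-(methoxymethyl)-6-methylphenoxy]-3-formyl-4-(methoxymethoxy)-6-methylbenzoate
Conditions: Cs2CO3 (1.5 equiv), DMSO, 70 °C, argon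
Reagents that add atoms: none
Why: Nucleophilic aromatic substitution (addition–elimination): the C–F carbon is activated by the ortho formyl group and the ortho ester, fluoride is the best leaving group for this mechanism, and the out-of-plane approach of the phenoxide should tolerate the four ortho substituents.

Step 10
Reactants: 15 methyl 2-[2,4-bis(methoxymethoxy)-3-(methoxymethyl)-6-methylphenoxy]-3-formyl-4-(methoxymethoxy)-6-methylbenzoate
Product: 16 methyl 2-[2,4-dihydroxy-3-(methoxymethyl)-6-methylphenoxy]-3-formyl-4-hydroxy-6-methylbenzoate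
Conditions: HCl (1.25 M in MeOH, 6 equiv), 0 °C to rt; NaHCO3 (aq.) work-up
Reagents that add atoms: none
Why: Acid-catalysed methanolysis of the three aryl MOM acetals (transacetalisation to dimethoxymethane) frees the phenols, while methanol as solvent returns any benzylic cation to the same methyl ether, so the masked bridge carbon should survive.

Step 11
Reactants: 16 methyl 2-[2,4-dihydroxy-3-(methoxymethyl)-6-methylphenoxy]-3-formyl-4-hydroxy-6-methylbenzoate; 17 methyl orsellinate (methyl 2,4-dihydroxy-6-methylbenzoate)
Product: 19 Praesorether F, via ortho-quinone methide 18 (not isolated)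
Conditions: 17 (8 equiv), p-TsOH·H2O (10 mol %), 1,4-dioxane, 60 °C, 16 added over 4 h
Reagents that add atoms: none
Why: Protonation of the benzylic methoxy group of 16 and loss of methanol, pushed by either ring B hydroxyl ortho to the CH2 group, gives ortho-quinone methide 18 (in equilibrium with its O-protonated benzylic cation), which is captured at its exocyclic carbon by C3 of 17 in a Friedel–Crafts-type conjugate addition, and tautomerisation restores both aromatic rings. The closest known reaction type is the acid- or heat-induced capture of ortho-quinone methides from 2-hydroxybenzyl alcohols and ethers by resorcinol and phloroglucinol carbon nucleophiles, as used for methylene-bridged polyketide dimers and for benzyl depsidones from hydroxymethyl depsidones. No ring is closed and no stereocentre is formed, so only regio- and chemoselectivity matter. Attack at C3 of 17 and not at C5 is expected because C3 is activated by two ortho hydroxyls, each able to hydrogen-bond to the quinone methide oxygen, and is flanked only by OH groups, whereas C5 is flanked by the methyl group; alkyl orsellinates are known to be alkylated at C3 by stabilised cations. Self-alkylation at the one free C–H of ring B (in 16 or in 19) should be held back by the large excess of 17 and the slow addition of 16, which keeps the electrophile dilute. The chelated aldehyde and both methyl esters should be inert to catalytic acid at 60 °C, and since all phenols are already free the step should deliver the natural product directly.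

## Compound list

1 | orcinol (5-methylbenzene-1,3-diol) | Cc1cc(O)cc(O)c1 | starting material
2 | 1,3-bis(methoxymethoxy)-5-methylbenzene | COCOc1cc(C)cc(OCOC)c1 | intermediate
3 | [2,6-bis(methoxymethoxy)-4-methylphenyl]lithium (not isolated) | [Li]c1c(OCOC)cc(C)cc1OCOC | intermediate
4 | 1,3-bis(methoxymethoxy)-2-(methoxymethyl)-5-methylbenzene | COCc1c(OCOC)cc(C)cc1OCOC | intermediate
5 | 2-bromo-3,5-bis(methoxymethoxy)-4-(methoxymethyl)-1-methylbenzene | COCc1c(OCOC)cc(C)c(Br)c1OCOC | intermediate
6 | [2,4-bis(methoxymethoxy)-3-(methoxymethyl)-6-methylphenyl]lithium (not isolated) | COCc1c(OCOC)cc(C)c([Li])c1OCOC | intermediate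
7 | dimethyl [2,4-bis(methoxymethoxy)-3-(methoxymethyl)-6-methylphenyl]boronate (not isolated) | COCc1c(OCOC)cc(C)c(B(OC)OC)c1OCOC | intermediate
8 | 2,4-bis(methoxymethoxy)-3-(methoxymethyl)-6-methylphenol | COCc1c(OCOC)cc(C)c(O)c1OCOC | intermediate
9 | 3-fluoro-5-methylphenol | Cc1cc(O)cc(F)c1 | starting material
10 | 1-fluoro-3-(methoxymethoxy)-5-methylbenzene | COCOc1cc(C)cc(F)c1 | intermediate
11 | 2-bromo-1-fluoro-5-(methoxymethoxy)-3-methylbenzene | COCOc1cc(C)c(Br)c(F)c1 | intermediate
12 | [3-bromo-2-fluoro-6-(methoxymethoxy)-4-methylphenyl]lithium (not isolated) | COCOc1cc(C)c(Br)c(F)c1[Li] | intermediate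
13 | 3-bromo-2-fluoro-6-(methoxymethoxy)-4-methylbenzaldehyde | COCOc1cc(C)c(Br)c(F)c1C=O | intermediate
14 | methyl 2-fluoro-3-formyl-4-(methoxymethoxy)-6-methylbenzoate | COCOc1cc(C)c(C(=O)OC)c(F)c1C=O | intermediate
15 | methyl 2-[2,4-bis(methoxymethoxy)-3-(methoxymethyl)-6-methylphenoxy]-3-formyl-4-(methoxymethoxy)-6-methylbenzoate | COCOc1cc(C)c(C(=O)OC)c(Oc2c(C)cc(OCOC)c(COC)c2OCOC)c1C=O | intermediate
16 | methyl 2-[2,4-dihydroxy-3-(methoxymethyl)-6-methylphenoxy]-3-formyl-4-hydroxy-6-methylbenzoate | COCc1c(O)cc(C)c(Oc2c(C=O)c(O)cc(C)c2C(=O)OC)c1O | intermediate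
17 | methyl orsellinate (methyl 2,4-dihydroxy-6-methylbenzoate) | COC(=O)c1c(C)cc(O)cc1O | starting material
18 | ortho-quinone methide, methyl 3-formyl-4-hydroxy-2-[(2-hydroxy-6-methyl-3-methylidene-4-oxocyclohexa-1,5-dien-1-yl)oxy]-6-methylbenzoate (not isolated) | C=C1C(=O)C=C(C)C(Oc2c(C=O)c(O)cc(C)c2C(=O)OC)=C1O | intermediate
19 | Praesorether F, methyl 3-{[3-(2-formyl-3-hydroxy-6-(methoxycarbonyl)-5-methylphenoxy)-2,6-dihydroxy-4-methylphenyl]methyl}-2,4-dihydroxy-6-methylbenzoate | COC(=O)c1c(C)cc(O)c(Cc2c(O)cc(C)c(Oc3c(C=O)c(O)cc(C)c3C(=O)OC)c2O)c1O | target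

## Summary

Total step count: 11
Longest linear sequence: 7 steps (steps 1–4, 9, 10, 11; the ring C branch, steps 5–8, 9, 10, 11, is equally long)

Steps most likely to fail, riskiest first:

1. Step 11. The quinone methide may be consumed by self-alkylation through the one free C–H of ring B (in 16 or in 19), giving oligomers faster than 17 captures it. The fallback sets out from 16 and returns at 19 and blocks that position. NBS (1.0 equiv, MeCN, −20 °C) should brominate 16 at the only ring B C–H (ortho and para to the ring B hydroxyls; ring C is deactivated by CHO and CO2Me) to give the bromo triol F1. F1 is coupled with 17 under the conditions of step 11, through the bromo ortho-quinone methide F2, to the brominated target F3, in which ring B has no nucleophilic C–H left. Hydrogenolysis of the C–Br bond (H2 1 atm, Pd/C, NaOAc, EtOAc, rt, stopped when the bromide is consumed) should then give 19.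

2. Step 9. Addition of the di-ortho-substituted phenoxide to the C–F carbon may be too slow beside the twisted ortho ester, so that decomposition of the electron-rich phenoxide or of the aldehyde takes over. The fallback sets out from 8 and 13 and returns at 15 and closes the ether before the ester is in place. SNAr of 8 on 13 (Cs2CO3, DMSO, 80 °C), whose fluorine is flanked by the formyl group and a compact bromine, should give the bromo diaryl ether F4. Methoxycarbonylation of F4 (Pd(OAc)2, Xantphos, CO, NEt3, MeOH, toluene, 100 °C) should then give 15.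

3. Step 8. Oxidative addition at the di-ortho-substituted, electron-rich C–Br bond may stall, or methanol may displace the activated fluoride once the ester is formed. The fallback sets out from 13 and returns at 14 and introduces the ester through an organolithium. 13 is converted into its dimethyl acetal F5 (HC(OMe)3, PPTS cat., MeOH, rt). Bromine–lithium exchange (n-BuLi, THF, −78 °C) gives the acetal aryllithium F6, which is acylated by methyl chloroformate (ClCO2Me, −78 °C) to the acetal ester F7. Mild hydrolysis (PPTS, acetone/H2O, rt) should free the aldehyde, leave the aryl MOM ether and give 14.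

## Further compounds

F1 | step 11 | bromo triol, methyl 2-[5-bromo-2,4-dihydroxy-3-(methoxymethyl)-6-methylphenoxy]-3-formyl-4-hydroxy-6-methylbenzoate | COCc1c(O)c(Br)c(C)c(Oc2c(C=O)c(O)cc(C)c2C(=O)OC)c1O
F2 | step 11 | bromo ortho-quinone methide, methyl 2-[(5-bromo-2-hydroxy-6-methyl-3-methylidene-4-oxocyclohexa-1,5-dien-1-yl)oxy]-3-formyl-4-hydroxy-6-methylbenzoate (not isolated) | C=C1C(=O)C(Br)=C(C)C(Oc2c(C=O)c(O)cc(C)c2C(=O)OC)=C1O
F3 | step 11 | brominated target, methyl 3-{[3-bromo-5-(2-formyl-3-hydroxy-6-(methoxycarbonyl)-5-methylphenoxy)-2,6-dihydroxy-4-methylphenyl]methyl}-2,4-dihydroxy-6-methylbenzoate | COC(=O)c1c(C)cc(O)c(Cc2c(O)c(Br)c(C)c(Oc3c(C=O)c(O)cc(C)c3C(=O)OC)c2O)c1O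
F4 | step 9 | bromo diaryl ether, 3-bromo-2-[2,4-bis(methoxymethoxy)-3-(methoxymethyl)-6-methylphenoxy]-6-(methoxymethoxy)-4-methylbenzaldehyde | COCOc1cc(C)c(Br)c(Oc2c(C)cc(OCOC)c(COC)c2OCOC)c1C=O
F5 | step 8 | dimethyl acetal, 2-bromo-4-(dimethoxymethyl)-3-fluoro-5-(methoxymethoxy)-1-methylbenzene | COCOc1cc(C)c(Br)c(F)c1C(OC)OC
F6 | step 8 | acetal aryllithium, [3-(dimethoxymethyl)-2-fluoro-4-(methoxymethoxy)-6-methylphenyl]lithium (not isolated) | COCOc1cc(C)c([Li])c(F)c1C(OC)OC
F7 | step 8 | acetal ester, methyl 3-(dimethoxymethyl)-2-fluoro-4-(methoxymethoxy)-6-methylbenzoate | COCOc1cc(C)c(C(=O)OC)c(F)c1C(OC)OC
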